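A direct plan would etherify only the 4′-OH of (2S)-naringenin A1 with geranyl acetate A2 in a single step, under NiBr2(dme) and [Ir(dF(Me)ppy)2(dtbbpy)]PF6 with blue light, through the 4′-oxyl radical A3 and an η3-geranyl complex of divalent nickel derived from A2.
Its weakest operations would be:
(a) the site-selecting hydrogen-atom abstraction from A1, which would rest on a gap of a few kcal/mol between O–H bonds, while the more acidic 7-OH of A1 could be allylated by the nickel complex of A2 without any radical;
(b) the capture of A3 at nickel followed by C–O reductive elimination, an untested elementary step for a radical that tends to couple at carbon, with no hold on linear versus branched or E versus Z ether;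
(c) the carrying of the bought, ring-opening-prone C2 stereocenter of A1 through this unproven method as the only step, on precious enantiopure flavanone, with regioisomeric ethers that would be hard to remove.

**Plan of the new route**
Retrosynthesis: ring A is cut at C4a–C5 back to an acylketene, hence to dihydropyranone 12 (ring C with a CH2–dioxinone arm on the future C8a).
12 is cut at O1–C8a (cyclodehydration) and at C4–C4a (Claisen acylation) into Weinreb amide 7 and keto-dioxinone 9.
Ring order: ring B is bought and geranylated as a monophenol, ring C is closed around C2 (set by transfer hydrogenation), ring A is built last.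
Enabling feature: C8a bears the ring oxygen O1 and C4a the carbonyl C4, so ring C is the cyclic enol ether of a 1,3-diketone; its C4a=C8a bond is the third double bond of a dienylketene whose ketene and enol oxygens become 5-OH and 7-OH, both free, in a reagent-free step.
Thus no phenol is differentiated, no radical C–O coupling occurs, and C2 is made by catalysis and never meets base as a flavanone.

Key step: step 8

Abbreviation: geranyl = (2E)-3,7-dimethylocta-2,6-dien-1-yl.
Assumption: the (S,S)-TsDPEN ruthenium catalyst reduces aryl ketone 5 with the facial sense known for acetophenone, which gives the (S)-alcohol.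

**Route**

Step 1
Reactants: 1 methyl 4-hydroxybenzoate; 2 geranyl bromide
Product: 3 methyl 4-(geranyloxy)benzoate
Conditions: K2CO3 (1.5 equiv), DMF, rt, 12 h
Reagents that add atoms: none
Why: Williamson ether synthesis: the phenoxide displaces bromide at the primary allylic carbon by SN2, so the linear (E)-geranyl ether should form, and there is only one phenol to alkylate.

Step 2
Reactants: 3 methyl 4-(geranyloxy)benzoate; 4 N-methoxy-N-methylacetamide
Product: 5 3-[4-(geranyloxy)phenyl]-N-methoxy-N-methyl-3-oxopropanamide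
Conditions: 4 (2.5 equiv), LiN(iPr)2 (2.5 equiv), THF, −78 °C; then 3, −78 to 0 °C; AcOH quench
Reagents that add atoms: none
Why: Crossed Claisen condensation of the lithium enolate of 4 with the non-enolisable benzoate; the product is held as its enolate by the excess base, which should prevent a second addition.

Step 3
Reactants: 5 3-[4-(geranyloxy)phenyl]-N-methoxy-N-methyl-3-oxopropanamide
Product: 6 (3S)-3-[4-(geranyloxy)phenyl]-3-hydroxy-N-methoxy-N-methylpropanamide
Conditions: RuCl[(S,S)-TsDPEN](p-cymene) (1 mol%), HCO2H/Et3N (5:2), EtOAc, 30 °C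
Reagents that add atoms: none
Why: Noyori asymmetric transfer hydrogenation of an aryl ketone: the ruthenium hydride of the (S,S)-catalyst should add to the face that gives the (S)-benzylic alcohol (aryl group under the cymene ring by CH/π contact), which sets C2 of the target, and it does not reduce isolated trisubstituted olefins.

Step 4
Reactants: 6 (3S)-3-[4-(geranyloxy)phenyl]-3-hydroxy-N-methoxy-N-methylpropanamide
Product: 7 (3S)-3-[(tert-butyldimethylsilyl)oxy]-3-[4-(geranyloxy)phenyl]-N-methoxy-N-methylpropanamide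
Conditions: TBSCl (1.3 equiv), imidazole (2.5 equiv), DMF, rt
Reagents that add atoms: tert-butyldimethylsilyl chloride CC(C)(C)[Si](C)(C)Cl
Why: Imidazole-promoted silylation of the secondary alcohol masks the hydroxyl, so that no alkoxide can undergo retro-aldol cleavage or quench the dianion in step 6.

Step 5
Reactants: 8 2,2,6-trimethyl-4H-1,3-dioxin-4-one
Product: 9 2,2-dimethyl-6-(2-oxopropyl)-4H-1,3-dioxin-4-one
Conditions: 8 (2.0 equiv), LiN(SiMe3)2 (2.0 equiv), THF, −78 °C; AcCl (1.0 equiv), −78 °C; AcOH quench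
Reagents that add atoms: acetyl chloride CC(=O)Cl
Why: γ-Acylation of the lithium dienolate of the dioxinone (vinylogous Claisen condensation), a known type of access to such keto-dioxinones; the second equivalent of dienolate takes the acidic proton of the product.

Step 6
Reactants: 7 (3S)-3-[(tert-butyldimethylsilyl)oxy]-3-[4-(geranyloxy)phenyl]-N-methoxy-N-methylpropanamide; 9 2,2-dimethyl-6-(2-oxopropyl)-4H-1,3-dioxin-4-one
Product: 10 6-{(6S)-6-[(tert-butyldimethylsilyl)oxy]-6-[4-(geranyloxy)phenyl]-2,4-dioxohexyl}-2,2-dimethyl-4H-1,3-dioxin-4-one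
Conditions: 9 (2.5 equiv), LiN(iPr)2 (5.0 equiv), THF, −78 °C, 1 h; then 7 (1.0 equiv), −78 to −30 °C; AcOH quench at −78 °C; crude product used at once
Reagents that add atoms: none
Why: Claisen-type C-acylation of a 1,3-dicarbonyl dianion at its terminal, more basic carbon by a Weinreb amide, a known way to diketo-dioxinones; the chelated tetrahedral intermediate stops at the ketone stage and the benzylic stereocenter carries no acidic hydrogen.

Step 7
Reactants: 10 6-{(6S)-6-[(tert-butyldimethylsilyl)oxy]-6-[4-(geranyloxy)phenyl]-2,4-dioxohexyl}-2,2-dimethyl-4H-1,3-dioxin-4-one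
Product: 12 (2S)-6-[(2,2-dimethyl-4-oxo-4H-1,3-dioxin-6-yl)methyl]-2-[4-(geranyloxy)phenyl]-2,3-dihydro-4H-pyran-4-one, via hydroxy diketo-dioxinone 11 (not isolated)
Conditions: HF·pyridine, pyridine, THF, 0 °C to rt; then PPTS (20 mol%), CH2Cl2, rt
Reagents that add atoms: none
Why: Fluoride frees the δ-hydroxyl, which adds to the distal ketone (six-membered ring) and loses water under mild acid to give the vinylogous ester, the classical cyclodehydration of δ-hydroxy-β-diketones to 2,3-dihydro-4H-pyran-4-ones; the C–O bond at C2 is not broken, so the (S) configuration should be kept, and the buffered fluoride source and the mild acid are too weak to ionise the geranyl ether.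

Step 8
Reactants: 12 (2S)-6-[(2,2-dimethyl-4-oxo-4H-1,3-dioxin-6-yl)methyl]-2-[4-(geranyloxy)phenyl]-2,3-dihydro-4H-pyran-4-one
Product: 16 (2S)-4′-O-geranylnaringenin (target), via acylketene 13 (not isolated), via hydroxydienylketene 14 (not isolated), via cyclohexadienone 15 (not isolated)
Conditions: slow addition of 12 to toluene at 110 °C (final 2 mM), Ar, 1 h
Reagents that add atoms: none
Why: Proposed new method: heating splits acetone from the dioxinone (retro-hetero-Diels–Alder) to give acylketene 13, whose ketone enolises toward the doubly activated CH2 to hydroxydienylketene 14, in which the ketene C=C, the enol C=C and the C5=C6 bond of the pyranone form a hexatriene. Thermal disrotatory 6π-electrocyclisation joins the ketene carbon to pyranone C5 (the C4a–C5 bond of the target, ring A closed as a six-membered carbocycle) to give cyclohexadienone 15, which enolises to the arene with the ketene oxygen as 5-OH and the enol oxygen as 7-OH. The closest known reactions are the closing stage of the Danheiser benzannulation (dienylketene to phenol) and the thermolysis of dioxinones to acylketenes. No stereocenter is formed; C2 is a spectator, and since neither acid nor base is present, ring C cannot open by retro-oxa-Michael reaction and the geranyl ether cannot ionise. The step needs C-acylation at C4a in preference to lactonisation to a 4-hydroxy-2-pyranone and to aldol aromatisation to a resorcylate: the first is excluded because the C8a oxygen is already the ether O1 of ring C, the second because C4 lies trans to the arm across the ring C double bond. High dilution should keep the ketene from acylating the phenols of the product.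

**Compound list**

1 | methyl 4-hydroxybenzoate | COC(=O)c1ccc(O)cc1 | starting material
2 | geranyl bromide, (2E)-1-bromo-3,7-dimethylocta-2,6-diene | CC(C)=CCC/C(C)=C/CBr | starting material
3 | methyl 4-(geranyloxy)benzoate | CC(C)=CCC/C(C)=C/COc1ccc(C(=O)OC)cc1 | intermediate
4 | N-methoxy-N-methylacetamide | CC(=O)N(C)OC | starting material
5 | 3-[4-(geranyloxy)phenyl]-N-methoxy-N-methyl-3-oxopropanamide | CC(C)=CCC/C(C)=C/COc1ccc(C(=O)CC(=O)N(C)OC)cc1 | intermediate
6 | (3S)-3-[4-(geranyloxy)phenyl]-3-hydroxy-N-methoxy-N-methylpropanamide | CC(C)=CCC/C(C)=C/COc1ccc([C@@H](O)CC(=O)N(C)OC)cc1 | intermediate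
7 | (3S)-3-[(tert-butyldimethylsilyl)oxy]-3-[4-(geranyloxy)phenyl]-N-methoxy-N-methylpropanamide | CC(C)=CCC/C(C)=C/COc1ccc([C@@H](O[Si](C)(C)C(C)(C)C)CC(=O)N(C)OC)cc1 | intermediate
8 | 2,2,6-trimethyl-4H-1,3-dioxin-4-one | CC1=CC(=O)OC(C)(C)O1 | starting material
9 | 2,2-dimethyl-6-(2-oxopropyl)-4H-1,3-dioxin-4-one | CC(=O)CC1=CC(=O)OC(C)(C)O1 | intermediate
10 | 6-{(6S)-6-[(tert-butyldimethylsilyl)oxy]-6-[4-(geranyloxy)phenyl]-2,4-dioxohexyl}-2,2-dimethyl-4H-1,3-dioxin-4-one | CC(C)=CCC/C(C)=C/COc1ccc([C@@H](O[Si](C)(C)C(C)(C)C)CC(=O)CC(=O)CC2=CC(=O)OC(C)(C)O2)cc1 | intermediate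
11 | 6-{(6S)-6-[4-(geranyloxy)phenyl]-6-hydroxy-2,4-dioxohexyl}-2,2-dimethyl-4H-1,3-dioxin-4-one (hydroxy diketo-dioxinone) | CC(C)=CCC/C(C)=C/COc1ccc([C@@H](O)CC(=O)CC(=O)CC2=CC(=O)OC(C)(C)O2)cc1 | intermediate
12 | (2S)-6-[(2,2-dimethyl-4-oxo-4H-1,3-dioxin-6-yl)methyl]-2-[4-(geranyloxy)phenyl]-2,3-dihydro-4H-pyran-4-one | CC(C)=CCC/C(C)=C/COc1ccc([C@@H]2CC(=O)C=C(CC3=CC(=O)OC(C)(C)O3)O2)cc1 | intermediate
13 | 4-{(2S)-2-[4-(geranyloxy)phenyl]-4-oxo-3,4-dihydro-2H-pyran-6-yl}but-1-ene-1,3-dione (acylketene) | CC(C)=CCC/C(C)=C/COc1ccc([C@@H]2CC(=O)C=C(CC(=O)C=C=O)O2)cc1 | intermediate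
14 | 3-hydroxy-4-{(2S)-2-[4-(geranyloxy)phenyl]-4-oxo-3,4-dihydro-2H-pyran-6-yl}buta-1,3-dien-1-one, ketenyl and pyranonyl groups cis on the enol double bond (hydroxydienylketene) | CC(C)=CCC/C(C)=C/COc1ccc([C@@H]2CC(=O)C=C(/C=C(O)\C=C=O)O2)cc1 | intermediate
15 | (2S)-2-[4-(geranyloxy)phenyl]-7-hydroxy-2,3-dihydro-4H-chromene-4,5(4aH)-dione, both C4a epimers (cyclohexadienone) | CC(C)=CCC/C(C)=C/COc1ccc([C@@H]2CC(=O)C3C(=O)C=C(O)C=C3O2)cc1 | intermediate
16 | (2S)-4′-O-geranylnaringenin, (2S)-2-[4-(geranyloxy)phenyl]-5,7-dihydroxy-2,3-dihydro-4H-chromen-4-one | CC(C)=CCC/C(C)=C/COc1ccc([C@@H]2CC(=O)c3c(O)cc(O)cc3O2)cc1 | target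

**Count and risks**

Total steps: 8. Longest linear sequence: 7 steps (1, 2, 3, 4, 6, 7, 8).

Steps most likely to fail:

1. Step 8 (Proposed new method). What may go wrong: bimolecular consumption of the acylketene (dimerisation, acylation of product phenols), or failure of the hydroxydienylketene to reach the cisoid geometry, so that ring A does not close. The fallback uses known chemistry (ring A bought, C2 set by catalytic conjugate arylation), sets out from 2 and comes back at 16. Geranyl bromide 2 would alkylate 4-hydroxyphenylboronic acid (K2CO3, DMF) to give 4-(geranyloxy)phenylboronic acid F1. Commercial 5,7-dihydroxychromone would be silylated at its unchelated 7-OH (iPr3SiCl, imidazole, DMF) to give 5-hydroxy-7-[(triisopropylsilyl)oxy]-4H-chromen-4-one F2. Asymmetric conjugate addition of F1 to F2 under catalysis by divalent palladium (Pd(OCOCF3)2, t-BuPyOX of the enantiomer that leads to the (2S) adduct, NH4PF6, H2O, ClCH2CH2Cl, 60 °C) would give (2S)-2-[4-(geranyloxy)phenyl]-5-hydroxy-7-[(triisopropylsilyl)oxy]-2,3-dihydro-4H-chromen-4-one F3. HF·pyridine (THF, 0 °C) would then release 16 without base.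

2. Step 6. What may go wrong: proton transfer to the dianion or β-elimination of silanolate from the amide outruns acylation, so that conversion stalls. The fallback sets out from 7 and comes back at 10. Reduction of 7 with iBu2AlH (THF, −78 °C) would give (3S)-3-[(tert-butyldimethylsilyl)oxy]-3-[4-(geranyloxy)phenyl]propanal F4. Aldol addition of the dianion of 9 to this more electrophilic partner at −78 °C would give 6-{(6S)-6-[(tert-butyldimethylsilyl)oxy]-6-[4-(geranyloxy)phenyl]-4-hydroxy-2-oxohexyl}-2,2-dimethyl-4H-1,3-dioxin-4-one F5 as a mixture of carbinol epimers. Dess–Martin periodinane (CH2Cl2, 0 °C) would oxidise it to 10.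

3. Step 7. What may go wrong: aldol aromatisation of the diketo-dioxinone to a resorcylate in competition with ring C closure, or ionisation at the benzylic C–O bond under acid with loss of configuration. The fallback sets out from 7 and comes back at 13; ring C would be closed before any dioxinone is present, on a dioxo ester that cannot aromatise in this way. Acylation of the dianion of methyl acetoacetate (NaH, then n-BuLi, THF, 0 °C) by 7 would give methyl (7S)-7-[(tert-butyldimethylsilyl)oxy]-7-[4-(geranyloxy)phenyl]-3,5-dioxoheptanoate F6. Desilylation and cyclodehydration (HF·pyridine, then AcOH) would give methyl {(2S)-2-[4-(geranyloxy)phenyl]-4-oxo-3,4-dihydro-2H-pyran-6-yl}acetate F7. Me3SnOH (ClCH2CH2Cl, 70 °C) would give {(2S)-2-[4-(geranyloxy)phenyl]-4-oxo-3,4-dihydro-2H-pyran-6-yl}acetic acid F8, to be used at once. Coupling with Meldrum's acid (N,N′-dicyclohexylcarbodiimide, DMAP, CH2Cl2, 0 °C) would give the acyl Meldrum's acid 5-(2-{(2S)-2-[4-(geranyloxy)phenyl]-4-oxo-3,4-dihydro-2H-pyran-6-yl}-1-hydroxyethylidene)-2,2-dimethyl-1,3-dioxane-4,6-dione F9. Heated in dilute toluene, F9 would lose acetone and CO2 to give acylketene 13 and hence 16.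

Further compounds
F1 | step 8 | 4-(geranyloxy)phenylboronic acid | CC(C)=CCC/C(C)=C/COc1ccc(B(O)O)cc1
F2 | step 8 | 5-hydroxy-7-[(triisopropylsilyl)oxy]-4H-chromen-4-one | O=c1ccoc2cc(O[Si](C(C)C)(C(C)C)C(C)C)cc(O)c12
F3 | step 8 | (2S)-2-[4-(geranyloxy)phenyl]-5-hydroxy-7-[(triisopropylsilyl)oxy]-2,3-dihydro-4H-chromen-4-one | CC(C)=CCC/C(C)=C/COc1ccc([C@@H]2CC(=O)c3c(O)cc(O[Si](C(C)C)(C(C)C)C(C)C)cc3O2)cc1
F4 | step 6 | (3S)-3-[(tert-butyldimethylsilyl)oxy]-3-[4-(geranyloxy)phenyl]propanal | CC(C)=CCC/C(C)=C/COc1ccc([C@@H](O[Si](C)(C)C(C)(C)C)CC=O)cc1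
F5 | step 6 | 6-{(6S)-6-[(tert-butyldimethylsilyl)oxy]-6-[4-(geranyloxy)phenyl]-4-hydroxy-2-oxohexyl}-2,2-dimethyl-4H-1,3-dioxin-4-one (C4 epimers) | CC(C)=CCC/C(C)=C/COc1ccc([C@@H](O[Si](C)(C)C(C)(C)C)CC(O)CC(=O)CC2=CC(=O)OC(C)(C)O2)cc1
F6 | step 7 | methyl (7S)-7-[(tert-butyldimethylsilyl)oxy]-7-[4-(geranyloxy)phenyl]-3,5-dioxoheptanoate | CC(C)=CCC/C(C)=C/COc1ccc([C@@H](O[Si](C)(C)C(C)(C)C)CC(=O)CC(=O)CC(=O)OC)cc1
F7 | step 7 | methyl {(2S)-2-[4-(geranyloxy)phenyl]-4-oxo-3,4-dihydro-2H-pyran-6-yl}acetate | CC(C)=CCC/C(C)=C/COc1ccc([C@@H]2CC(=O)C=C(CC(=O)OC)O2)cc1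
F8 | step 7 | {(2S)-2-[4-(geranyloxy)phenyl]-4-oxo-3,4-dihydro-2H-pyran-6-yl}acetic acid | CC(C)=CCC/C(C)=C/COc1ccc([C@@H]2CC(=O)C=C(CC(=O)O)O2)cc1
F9 | step 7 | 5-(2-{(2S)-2-[4-(geranyloxy)phenyl]-4-oxo-3,4-dihydro-2H-pyran-6-yl}-1-hydroxyethylidene)-2,2-dimethyl-1,3-dioxane-4,6-dione | CC(C)=CCC/C(C)=C/COc1ccc([C@@H]2CC(=O)C=C(CC(O)=C3C(=O)OC(C)(C)OC3=O)O2)cc1
A1 | direct plan | (2S)-naringenin | Oc1ccc([C@@H]2CC(=O)c3c(O)cc(O)cc3O2)cc1
A2 | direct plan | geranyl acetate | CC(C)=CCC/C(C)=C/COC(C)=O
A3 | direct plan | (2S)-naringenin 4′-oxyl radical | [O]c1ccc([C@@H]2CC(=O)c3c(O)cc(O)cc3O2)cc1
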